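**Retrosynthetic overview**
1. Target ⇒ hydrogenolysis of three benzyl ethers plus protonation ⇒ tribenzyl bis(sulfate) salt ⇒ double O-sulfation of a tribenzyl diaryl ether diol. The only two free OH groups of that diol are the ones that carry sulfate in the target.
2. Key disconnection: the diaryl ether C–O bond between C-1 of ring B (the tetraoxygenated ring) and the oxygen of ring A. Ring B serves as a p-quinone diazide (carbene, that is aryl cation, equivalent) and ring A as 5-(benzyloxy)resorcinol.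
3. Quinone diazide ⇒ 2,6-bis(benzyloxy)-1,4-benzoquinone (C–N bond at the more electrophilic carbonyl) ⇒ 3,5-bis(benzyloxy)phenol (para oxidation).
4. No ring is built. Rings A and B are bought as phloroglucinol benzyl ethers; ring B is dearomatised in the first two steps and re-aromatised in the key step.

Assumption: the target has no stereocentre or stereoaxis, so it is achiral and needs no stereocontrol; it is delivered as the free bis(hydrogen sulfate) drawn, and both phloroglucinol benzyl ethers are taken as catalogue items.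

**Step 1**
Reactants: 1 3,5-bis(benzyloxy)phenol
Product: 2 2,6-bis(benzyloxy)cyclohexa-2,5-diene-1,4-dione
Conditions: ON(SO3K)2 (2.5 equiv), KH2PO4 buffer (pH 6), acetone/H2O, 0 °C to rt
Reagents that add atoms: potassium nitrosodisulfonate, ON(SO3K)2, [K+].[K+].[O]N(S(=O)(=O)[O-])S(=O)(=O)[O-]
Why: Teuber oxidation, in which the nitroxyl radical abstracts the phenolic hydrogen and a second equivalent couples at the free para carbon, so collapse gives only the p-quinone and leaves the benzyl ethers untouched.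

**Step 2**
Reactants: 2 2,6-bis(benzyloxy)cyclohexa-2,5-diene-1,4-dione
Product: 4 4-diazo-3,5-bis(benzyloxy)cyclohexa-2,5-dien-1-one, via tosylhydrazone 3 (not isolated)
Conditions: TsNHNH2 (1.05 equiv), MeOH/CH2Cl2, 0 °C to rt; then Et3N (2 equiv), 0 °C; aqueous wash, short basic alumina plug, dark
Reagents that add atoms: 4-methylbenzenesulfonohydrazide (TsNHNH2), Cc1ccc(cc1)S(=O)(=O)NN
Why: Tosylhydrazone condensation followed by Bamford–Stevens-type loss of sulfinate is the standard entry to p-quinone diazides; the carbonyl between the two benzyloxy groups is the only one that is not a doubly vinylogous ester, so it is the more electrophilic one (as in known 1,2-additions to alkoxyquinones), and the low reduction potential of the dialkoxyquinone limits reduction by the hydrazide.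

**Step 3**
Reactants: 4 4-diazo-3,5-bis(benzyloxy)cyclohexa-2,5-dien-1-one; 5 5-(benzyloxy)benzene-1,3-diol
Product: 7 3,5-bis(benzyloxy)-4-[3-(benzyloxy)-5-hydroxyphenoxy]phenol, via oxonium ylide 6 (not isolated)
Conditions: Rh2(OAc)4 (2 mol%), 5 (3 equiv), 4 Å MS, DCE, 40 °C, 4 added over 4 h by syringe pump, dark
Reagents that add atoms: none
Why: Proposed new method: Rh2(OAc)4, a divalent rhodium dimer, expels N2 from p-quinone diazide 4 to give a catalyst-bound quinoid carbene that behaves as a masked 4-hydroxyaryl cation; a phenolic oxygen of 5 adds to the carbene carbon from above the ring plane, where the two in-plane benzyloxy groups do not block it, release of the catalyst re-aromatises ring B to oxonium ylide 6, and a proton shift to the phenolate gives 7, so aromatisation makes the C–O bond formation irreversible; attack through a ring carbon of 5 would build a tetra-ortho-oxygenated biaryl and is sterically disfavoured, azo coupling is held back by the neutral aprotic medium and the slow addition of 4, and the excess of 5 prevents a second insertion; the closest known reaction type is dirhodium-carbene O–H insertion of alcohols and phenols into α-diazocarbonyl compounds, together with quinoid carbene transfer to alkenes and arenes, which has not been shown for a di-ortho-alkoxy p-quinone diazide and a polyphenol as a diaryl ether synthesis.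

**Step 4**
Reactants: 7 3,5-bis(benzyloxy)-4-[3-(benzyloxy)-5-hydroxyphenoxy]phenol
Product: 9 disodium 3,5-bis(benzyloxy)-4-[3-(benzyloxy)-5-(sulfonatooxy)phenoxy]phenyl sulfate, via bis(pyridinium) salt 8 (not isolated)
Conditions: SO3·pyridine (6 equiv), pyridine, rt, 16 h; then aq NaHCO3 to pH 8; reversed-phase C18 (H2O/MeOH)
Reagents that add atoms: sulfur trioxide–pyridine complex, [O-]S(=O)(=O)[n+]1ccccc1; sodium hydrogencarbonate, [Na+].OC([O-])=O
Why: Phenol O-sulfation with a sulfur trioxide–amine complex reaches only the two free, unhindered OH groups, the benzyl ethers and the diaryl ether are inert, and the mildly basic work-up keeps the sulfate monoesters as stable sodium salts.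

**Step 5**
Reactants: 9 disodium 3,5-bis(benzyloxy)-4-[3-(benzyloxy)-5-(sulfonatooxy)phenoxy]phenyl sulfate
Product: 11 3,5-dihydroxy-4-[3-hydroxy-5-(sulfooxy)phenoxy]phenyl hydrogen sulfate (target), via disodium salt 10 (not isolated)
Conditions: H2 (1 atm), 10% Pd/C, MeOH, rt; filter; then HCl (2.0 equiv, 1.25 M in MeOH), 0 °C; filter off NaCl, concentrate cold, store at −20 °C
Reagents that add atoms: none
Why: Catalytic hydrogenolysis cleaves the three aryl benzyl ethers while aryl sulfate monoester anions are inert to H2/Pd in neutral methanol, and cold stoichiometric acid then protonates both sulfates faster than they hydrolyse; no stereocentre is involved.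

**Compound list**
1 | 3,5-bis(benzyloxy)phenol | Oc1cc(OCc2ccccc2)cc(OCc2ccccc2)c1 | starting material
2 | 2,6-bis(benzyloxy)cyclohexa-2,5-diene-1,4-dione | O=C1C=C(OCc2ccccc2)C(=O)C(OCc2ccccc2)=C1 | intermediate
3 | N'-[2,6-bis(benzyloxy)-4-oxocyclohexa-2,5-dien-1-ylidene]-4-methylbenzenesulfonohydrazide (tosylhydrazone) | O=C1C=C(OCc2ccccc2)C(=NNS(=O)(=O)c2ccc(C)cc2)C(OCc2ccccc2)=C1 | intermediate
4 | 4-diazo-3,5-bis(benzyloxy)cyclohexa-2,5-dien-1-one | O=C1C=C(OCc2ccccc2)C(=[N+]=[N-])C(OCc2ccccc2)=C1 | intermediate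
5 | 5-(benzyloxy)benzene-1,3-diol | Oc1cc(O)cc(OCc2ccccc2)c1 | starting material
6 | 4-{[3-(benzyloxy)-5-hydroxyphenyl]oxonio}-3,5-bis(benzyloxy)phenolate (oxonium ylide) | [O-]c1cc(OCc2ccccc2)c([OH+]c2cc(O)cc(OCc3ccccc3)c2)c(OCc2ccccc2)c1 | intermediate
7 | 3,5-bis(benzyloxy)-4-[3-(benzyloxy)-5-hydroxyphenoxy]phenol | Oc1cc(OCc2ccccc2)c(Oc2cc(O)cc(OCc3ccccc3)c2)c(OCc2ccccc2)c1 | intermediate
8 | bis(pyridinium) 3,5-bis(benzyloxy)-4-[3-(benzyloxy)-5-(sulfonatooxy)phenoxy]phenyl sulfate | c1cc[nH+]cc1.c1cc[nH+]cc1.[O-]S(=O)(=O)Oc1cc(OCc2ccccc2)c(Oc2cc(OS(=O)(=O)[O-])cc(OCc3ccccc3)c2)c(OCc2ccccc2)c1 | intermediate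
9 | disodium 3,5-bis(benzyloxy)-4-[3-(benzyloxy)-5-(sulfonatooxy)phenoxy]phenyl sulfate | [Na+].[Na+].[O-]S(=O)(=O)Oc1cc(OCc2ccccc2)c(Oc2cc(OS(=O)(=O)[O-])cc(OCc3ccccc3)c2)c(OCc2ccccc2)c1 | intermediate
10 | disodium 3,5-dihydroxy-4-[3-hydroxy-5-(sulfonatooxy)phenoxy]phenyl sulfate | [Na+].[Na+].[O-]S(=O)(=O)Oc1cc(O)c(Oc2cc(O)cc(OS(=O)(=O)[O-])c2)c(O)c1 | intermediate
11 | 3,5-dihydroxy-4-[3-hydroxy-5-(sulfooxy)phenoxy]phenyl hydrogen sulfate (CNP0460023.0, achiral) | O=S(=O)(O)Oc1cc(O)cc(Oc2c(O)cc(OS(=O)(=O)O)cc2O)c1 | target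

**Total step count:** 5
**Longest linear sequence:** 5 steps (1 → 2 → 4 → 7 → 9 → 11); 5 enters at step 3.

**Three steps most likely to fail**

Step 3 (the proposed new step).
- Risks: C-arylation of the very nucleophilic ring of 5, azo coupling, slow carbene formation at the flanked diazo carbon, and insertion into water.
- Fallback (known chemistry only): it sets out from 4 and comes back at 7. Compound 4 is protonated and treated with KI (H2SO4, MeCN/H2O, 0 °C, iododediazoniation) to give 3,5-bis(benzyloxy)-4-iodophenol F1. MOMCl and iPr2NEt in CH2Cl2 convert it into 1,3-bis(benzyloxy)-2-iodo-5-(methoxymethoxy)benzene F2. An Ullmann diaryl ether coupling with 5 (3 equiv; CuI, N,N-dimethylglycine, Cs2CO3, dioxane, 100 °C) gives 3-(benzyloxy)-5-[2,6-bis(benzyloxy)-4-(methoxymethoxy)phenoxy]phenol F3. HCl in MeOH at 40 °C removes the acetal and returns 7.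

Step 2.
- Risks: condensation at the unhindered carbonyl, or reduction of the quinone by the hydrazide.
- Fallback: it sets out from 2, avoids every diazo compound, and comes back at 7. Na2S2O4 in THF/H2O reduces 2 to 2,6-bis(benzyloxy)benzene-1,4-diol F4. MOMCl (1.0 equiv) and iPr2NEt cap the more acidic, unhindered 4-OH to give 2,6-bis(benzyloxy)-4-(methoxymethoxy)phenol F5.
- Ring A partner: it is made from commercial 5-bromoresorcinol. BnBr (1 equiv) and K2CO3 in acetone give 3-(benzyloxy)-5-bromophenol F6, and MOMCl then gives 1-(benzyloxy)-3-bromo-5-(methoxymethoxy)benzene F7.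
- Coupling and return: an Ullmann coupling in the opposite sense, hindered phenol F5 with unhindered bromide F7 (CuI, picolinic acid, K3PO4, DMSO, 90 °C), gives 1,3-bis(benzyloxy)-2-[3-(benzyloxy)-5-(methoxymethoxy)phenoxy]-5-(methoxymethoxy)benzene F8. HCl in MeOH then returns 7.

Step 5.
- Risks: loss of sulfate on the catalyst or during acid release, and strong adsorption of the polar product on carbon.
- Fallback: it sets out from 7 and comes back at 11, and it replaces the salt route by a neutral, chromatographable protected sulfate. ClSO2OCH2CCl3, Et3N and DMAP in THF give the bis(2,2,2-trichloroethyl) sulfate diester of 7 F9. BCl3 and pentamethylbenzene in CH2Cl2 at −78 °C remove the three benzyl groups without hydrogen to give the bis(2,2,2-trichloroethyl) sulfate diester triol F10. Zn and HCO2NH4 in MeOH at rt unmask both sulfates as diammonium 3,5-dihydroxy-4-[3-hydroxy-5-(sulfonatooxy)phenoxy]phenyl sulfate F11. Cold HCl (2.0 equiv) in MeOH gives 11.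

**Further compounds**
F1 | step 3 | 3,5-bis(benzyloxy)-4-iodophenol | Oc1cc(OCc2ccccc2)c(I)c(OCc2ccccc2)c1
F2 | step 3 | 1,3-bis(benzyloxy)-2-iodo-5-(methoxymethoxy)benzene | COCOc1cc(OCc2ccccc2)c(I)c(OCc2ccccc2)c1
F3 | step 3 | 3-(benzyloxy)-5-[2,6-bis(benzyloxy)-4-(methoxymethoxy)phenoxy]phenol | COCOc1cc(OCc2ccccc2)c(Oc2cc(O)cc(OCc3ccccc3)c2)c(OCc2ccccc2)c1
F4 | step 2 | 2,6-bis(benzyloxy)benzene-1,4-diol | Oc1cc(OCc2ccccc2)c(O)c(OCc2ccccc2)c1
F5 | step 2 | 2,6-bis(benzyloxy)-4-(methoxymethoxy)phenol | COCOc1cc(OCc2ccccc2)c(O)c(OCc2ccccc2)c1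
F6 | step 2 | 3-(benzyloxy)-5-bromophenol | Oc1cc(Br)cc(OCc2ccccc2)c1
F7 | step 2 | 1-(benzyloxy)-3-bromo-5-(methoxymethoxy)benzene | COCOc1cc(Br)cc(OCc2ccccc2)c1
F8 | step 2 | 1,3-bis(benzyloxy)-2-[3-(benzyloxy)-5-(methoxymethoxy)phenoxy]-5-(methoxymethoxy)benzene | COCOc1cc(OCc2ccccc2)c(Oc2cc(OCOC)cc(OCc3ccccc3)c2)c(OCc2ccccc2)c1
F9 | step 5 | 3,5-bis(benzyloxy)-4-{3-(benzyloxy)-5-[(2,2,2-trichloroethoxy)sulfonyloxy]phenoxy}phenyl 2,2,2-trichloroethyl sulfate | ClC(Cl)(Cl)COS(=O)(=O)Oc1cc(OCc2ccccc2)c(Oc2cc(OS(=O)(=O)OCC(Cl)(Cl)Cl)cc(OCc3ccccc3)c2)c(OCc2ccccc2)c1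
F10 | step 5 | 3,5-dihydroxy-4-{3-hydroxy-5-[(2,2,2-trichloroethoxy)sulfonyloxy]phenoxy}phenyl 2,2,2-trichloroethyl sulfate | ClC(Cl)(Cl)COS(=O)(=O)Oc1cc(O)c(Oc2cc(O)cc(OS(=O)(=O)OCC(Cl)(Cl)Cl)c2)c(O)c1
F11 | step 5 | diammonium 3,5-dihydroxy-4-[3-hydroxy-5-(sulfonatooxy)phenoxy]phenyl sulfate | [NH4+].[NH4+].[O-]S(=O)(=O)Oc1cc(O)c(Oc2cc(O)cc(OS(=O)(=O)[O-])c2)c(O)c1
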